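**Retrosynthetic overview**
- Both erythro side chains are cut at the carbinol (chelation-controlled reduction of α-aryloxy ketones), at the aryl–C(=O) bond (Weinreb ketone synthesis) and at the ArO–C bond (Mitsunobu reaction with ethyl (R)-lactate), back to a bis-guaiacyl oxolane.
- The oxolane is opened at O1–C5. C5 is a benzylic carbon para to the phenolic oxygen of its guaiacyl ring, so a seco-lignan with C5 as CH2 can be oxidised to the para-quinone methide and closed by the C2 hydroxyl.
- The seco-lignan is cut at C2–aryl (Felkin–Anh aryl Grignard addition to a 4-aryl-2,3-dimethylbutanal). The C5 CH2 comes from an aryl ketone made by opening (3R,4R)-3,4-dimethylsuccinic anhydride.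
- The two methyl-bearing centres come from oxidative homocoupling of an oxazolidinone propionimide.
- Ring order: the oxolane is the only ring formed (step 11); all arenes are bought.

Key step: step 11

Remark: the oxolane is numbered O1, C2 (aryl cis to the C3 methyl), C3, C4, C5 (aryl trans to the C4 methyl) throughout, also where both aryl groups are alike. Arylmagnesium bromide 8 is made once (step 5) as a titrated THF solution, kept under argon, and drawn on in steps 6 and 10. The phenol set free in step 7 is carried unprotected through steps 8 to 10 and consumes one extra equivalent of each basic or hydridic reagent.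

**Step 1**
Reactants: 1 (S)-4-benzyl-3-propanoyl-1,3-oxazolidin-2-one (two molecules per molecule of product)
Product: 3 (4S,4'S)-3,3'-[(2R,3R)-2,3-dimethylbutanedioyl]bis(4-benzyl-1,3-oxazolidin-2-one), via lithium Z-enolate 2 (not isolated)
Conditions: 1 (2 equiv), LiN(iPr)2 (1.1 equiv per imide), THF, −78 °C; then TiCl4 (1.1 equiv per imide), −78 °C → rt; crystallisation
Reagents that add atoms: a second molecule of imide 1, CCC(=O)N1[C@@H](Cc2ccccc2)COC1=O
Why: Oxidative homocoupling of a chelated imide Z-enolate (one-electron oxidation by TiCl4, then C–C coupling of two enolate-derived units) is a known route to 2,3-dialkylsuccinyl bis-imides; each new bond should form on the enolate face away from the C4 benzyl group of the (S)-auxiliary, which makes both methyl-bearing centres R, and the meso-type diastereomer is removed by crystallisation.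

**Step 2**
Reactants: 3 (4S,4'S)-3,3'-[(2R,3R)-2,3-dimethylbutanedioyl]bis(4-benzyl-1,3-oxazolidin-2-one)
Product: 4 (2R,3R)-2,3-dimethylbutanedioic acid
Conditions: LiOH, H2O2 (30% aq), THF/H2O, 0 °C; aq Na2SO3; HCl to pH 1
Reagents that add atoms: hydrogen peroxide (as LiOOH), OO
Why: Hydroperoxide cleavage of N-acyl oxazolidinones attacks the exocyclic carbonyl, so the diacid should be released without epimerisation of the α-centres and the auxiliary is recovered.

**Step 3**
Reactants: 4 (2R,3R)-2,3-dimethylbutanedioic acid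
Product: 5 (3R,4R)-3,4-dimethyloxolane-2,5-dione (trans anhydride)
Conditions: AcCl (neat), 50 °C; evaporation
Reagents that add atoms: none
Why: Cyclodehydration of a succinic acid with acetyl chloride gives the five-membered anhydride, and at this temperature no enolisation is expected, so the trans-dimethyl arrangement is kept.

**Step 4**
Reactants: 6 4-bromo-2-methoxyphenol
Product: 7 1-(benzyloxy)-4-bromo-2-methoxybenzene
Conditions: BnBr, K2CO3, DMF, rt
Reagents that add atoms: benzyl bromide, BrCc1ccccc1
Why: Williamson etherification of the phenoxide with a benzylic bromide.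

**Step 5**
Reactants: 7 1-(benzyloxy)-4-bromo-2-methoxybenzene
Product: 8 [4-(benzyloxy)-3-methoxyphenyl]magnesium bromide (titrated THF stock solution, stored under argon)
Conditions: Mg turnings (1.3 equiv), I2 (cat.), THF, 40 °C; titration
Reagents that add atoms: magnesium, [Mg]
Why: Grignard reagent formation by oxidative insertion of magnesium into the aryl C–Br bond, to which the benzyl and methyl ethers are inert; the solution is made on a scale that serves steps 6 and 10.

**Step 6**
Reactants: 8 [4-(benzyloxy)-3-methoxyphenyl]magnesium bromide; 5 (3R,4R)-3,4-dimethyloxolane-2,5-dione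
Product: 9 (2R,3R)-4-[4-(benzyloxy)-3-methoxyphenyl]-2,3-dimethyl-4-oxobutanoic acid
Conditions: 8 (1.0 equiv) added to 5 (1.2 equiv), THF, −78 → −20 °C; aq HCl
Reagents that add atoms: none
Why: Mono-addition of an aryl Grignard reagent to a cyclic anhydride stops at the keto carboxylate at low temperature; the anhydride is C2-symmetric, so either carbonyl gives the same keto acid and neither stereocentre is touched.

**Step 7**
Reactants: 9 (2R,3R)-4-[4-(benzyloxy)-3-methoxyphenyl]-2,3-dimethyl-4-oxobutanoic acid
Product: 11 (2R,3S)-4-(4-hydroxy-3-methoxyphenyl)-2,3-dimethylbutanoic acid, via phenolic keto acid 10 (not isolated)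
Conditions: H2 (3 atm), 10% Pd/C, AcOH, HClO4 (cat.), rt
Reagents that add atoms: none
Why: Acid-promoted hydrogenolysis over Pd reduces the electron-rich aryl ketone to the methylene (the classical reduction of β-aroylpropionic acids) and removes the benzyl ether in the same operation; the two stereocentres are not involved, and the C3 descriptor changes from R to S only because C4 loses its oxygen.

**Step 8**
Reactants: 11 (2R,3S)-4-(4-hydroxy-3-methoxyphenyl)-2,3-dimethylbutanoic acid
Product: 12 (2R,3S)-4-(4-hydroxy-3-methoxyphenyl)-N-methoxy-N,2,3-trimethylbutanamide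
Conditions: MeNHOMe·HCl, N-ethyl-N'-(3-dimethylaminopropyl)carbodiimide hydrochloride (EDC·HCl), 1-hydroxybenzotriazole, N-methylmorpholine, CH2Cl2, 0 °C → rt
Reagents that add atoms: N,O-dimethylhydroxylamine hydrochloride, CNOC.Cl
Why: Carbodiimide/hydroxybenzotriazole amide coupling, in which the amine should take the active ester much faster than the phenol and the α-centre is not epimerised under weakly basic conditions.

**Step 9**
Reactants: 12 (2R,3S)-4-(4-hydroxy-3-methoxyphenyl)-N-methoxy-N,2,3-trimethylbutanamide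
Product: 13 (2R,3S)-4-(4-hydroxy-3-methoxyphenyl)-2,3-dimethylbutanal
Conditions: iBu2AlH (2.5 equiv), THF, −78 °C; aq KNaC4H4O6 (potassium sodium tartrate)
Reagents that add atoms: none
Why: Hydride reduction of a Weinreb amide stops at the aldehyde because the chelated tetrahedral adduct survives until work-up; the first equivalent of hydride is consumed by the phenol, and the aldehyde is used at once to avoid α-epimerisation.

**Step 10**
Reactants: 13 (2R,3S)-4-(4-hydroxy-3-methoxyphenyl)-2,3-dimethylbutanal; 8 [4-(benzyloxy)-3-methoxyphenyl]magnesium bromide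
Product: 14 (1S,2R,3S)-1-[4-(benzyloxy)-3-methoxyphenyl]-4-(4-hydroxy-3-methoxyphenyl)-2,3-dimethylbutan-1-ol
Conditions: 8 (3 equiv, stock solution from step 5) added to 13, THF, −78 °C; aq NH4Cl
Reagents that add atoms: none
Why: Felkin–Anh addition of an aryl Grignard reagent to an α-methyl aldehyde: with the sec-alkyl chain anti to the nucleophile and attack past the α-hydrogen, the new C1 carbinol should form 1,2-syn to the C2 methyl (1S); the first equivalent of reagent deprotonates the phenol, and the 1,2-anti epimer is removed by chromatography.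

**Step 11**
Reactants: 14 (1S,2R,3S)-1-[4-(benzyloxy)-3-methoxyphenyl]-4-(4-hydroxy-3-methoxyphenyl)-2,3-dimethylbutan-1-ol
Product: 16 (2S,3R,4R,5R)-2-[4-(benzyloxy)-3-methoxyphenyl]-5-(4-hydroxy-3-methoxyphenyl)-3,4-dimethyloxolane, via para-quinone methide 15 (not isolated)
Conditions: Ag2O (3 equiv), anhydrous Na2SO4, CH2Cl2 (0.01 M), rt, dark
Reagents that add atoms: none
Why: Ag2O takes two electrons and two protons from the only free phenol (phenoxyl radical, then loss of a C5 benzylic hydrogen) to give para-quinone methide 15, and the C2 hydroxyl adds to the exocyclic methide carbon in a 1,6-oxa-Michael addition that re-aromatises the ring and forms O1–C5. The closest known reaction type is the Ag2O or DDQ oxidation of 4-alkylguaiacols to quinone methides with intramolecular capture by a hydroxyl group, as in biomimetic lignan cyclisations. The oxolane closes in a 5-exo-trig mode. The new C5 centre is controlled by the C4 methyl: allylic 1,3-strain holds the C4–H bond in the plane of the methide, so the tethered oxygen attacks the face opposite that methyl and the aryl group ends trans to it (5R), and reversal through the quinone methide would lead to the same, more stable epimer. The step needs oxidation at one arene only and O- rather than C-capture: the benzyl ether blocks quinone methide formation at C2 (so the 2,3-cis relation from step 10 is kept), and neutral, acid-free, dilute conditions disfavour Friedel–Crafts attack by the benzyl-capped arene, tautomerisation to the styrene and intermolecular phenol addition.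

**Step 12**
Reactants: 16 (2S,3R,4R,5R)-2-[4-(benzyloxy)-3-methoxyphenyl]-5-(4-hydroxy-3-methoxyphenyl)-3,4-dimethyloxolane
Product: 17 4,4'-[(2S,3R,4R,5R)-3,4-dimethyloxolane-2,5-diyl]bis(2-methoxyphenol)
Conditions: H2 (1 atm), 10% Pd/C, EtOAc, rt; stopped at one equivalent of uptake
Reagents that add atoms: none
Why: Hydrogenolysis of an aryl benzyl ether over Pd under neutral conditions, where the O-benzyl bond should be cleaved much faster than the two benzylic C–O bonds of the oxolane ring.

**Step 13**
Reactants: 17 4,4'-[(2S,3R,4R,5R)-3,4-dimethyloxolane-2,5-diyl]bis(2-methoxyphenol); 18 ethyl (R)-lactate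
Product: 19 diethyl (2S,2'S)-2,2'-{[(2S,3R,4R,5R)-3,4-dimethyloxolane-2,5-diyl]bis[(2-methoxy-4,1-phenylene)oxy]}dipropanoate
Conditions: 18 (3 equiv), PPh3 (3 equiv), diisopropyl azodicarboxylate (3 equiv), THF, 0 °C → rt
Reagents that add atoms: a second equivalent of ethyl (R)-lactate 18, CCOC(=O)[C@@H](C)O
Why: Double Mitsunobu etherification of the two phenols with the secondary α-hydroxy ester proceeds by SN2 displacement of the oxyphosphonium group, so each lactate carbon is inverted from R to S.

**Step 14**
Reactants: 19 diethyl (2S,2'S)-2,2'-{[(2S,3R,4R,5R)-3,4-dimethyloxolane-2,5-diyl]bis[(2-methoxy-4,1-phenylene)oxy]}dipropanoate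
Product: 20 (2S,2'S)-2,2'-{[(2S,3R,4R,5R)-3,4-dimethyloxolane-2,5-diyl]bis[(2-methoxy-4,1-phenylene)oxy]}bis(N-methoxy-N-methylpropanamide)
Conditions: MeNHOMe·HCl (6 equiv), iPrMgCl (12 equiv), THF, −20 °C
Reagents that add atoms: N,O-dimethylhydroxylamine hydrochloride, CNOC.Cl; a second equivalent of N,O-dimethylhydroxylamine hydrochloride, CNOC.Cl
Why: Aminolysis of both esters by the magnesium amide of N,O-dimethylhydroxylamine (Weinreb amide formation), which at low temperature should be fast relative to deprotonation of the α-aryloxy centres.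

**Step 15**
Reactants: 20 (2S,2'S)-2,2'-{[(2S,3R,4R,5R)-3,4-dimethyloxolane-2,5-diyl]bis[(2-methoxy-4,1-phenylene)oxy]}bis(N-methoxy-N-methylpropanamide); 21 4-bromo-1,2-dimethoxybenzene
Product: 23 (2S,2'S)-2,2'-{[(2S,3R,4R,5R)-3,4-dimethyloxolane-2,5-diyl]bis[(2-methoxy-4,1-phenylene)oxy]}bis[1-(3,4-dimethoxyphenyl)propan-1-one], via arylmagnesium bromide 22 (not isolated)
Conditions: 21 (5 equiv), Mg, I2 (cat.), THF; the resulting reagent added to 20, THF, −20 → 0 °C; cold aq NH4Cl
Reagents that add atoms: a second equivalent of 4-bromo-1,2-dimethoxybenzene 21 (used as its Grignard reagent 22), COc1ccc(Br)cc1OC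
Why: Weinreb ketone synthesis at both amides: the magnesium-chelated tetrahedral adducts collapse only on aqueous quench, so there is no over-addition and the epimerisable α-aryloxy ketone never meets the basic reagent.

**Step 16**
Reactants: 23 (2S,2'S)-2,2'-{[(2S,3R,4R,5R)-3,4-dimethyloxolane-2,5-diyl]bis[(2-methoxy-4,1-phenylene)oxy]}bis[1-(3,4-dimethoxyphenyl)propan-1-one]
Product: 24 (1R,1'R,2S,2'S)-2,2'-{[(2S,3R,4R,5R)-3,4-dimethyloxolane-2,5-diyl]bis[(2-methoxy-4,1-phenylene)oxy]}bis[1-(3,4-dimethoxyphenyl)propan-1-ol] (CNP0116650.13)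
Conditions: Zn(BH4)2, Et2O, −20 → 0 °C; aq NH4Cl
Reagents that add atoms: none
Why: Chelation-controlled (Cram-chelate) reduction: zinc bridges the carbonyl oxygen and the α-aryloxy oxygen (helped by the ortho methoxy group) and hydride is delivered past the α-hydrogen, which should give the anti (erythro) 1R,2S alcohol in both side chains.

**Compound list**
1 | (S)-4-benzyl-3-propanoyl-1,3-oxazolidin-2-one | CCC(=O)N1[C@@H](Cc2ccccc2)COC1=O | starting material
2 | lithium Z-enolate of 1 | C/C=C(\O[Li])N1[C@@H](Cc2ccccc2)COC1=O | intermediate (not isolated)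
3 | (4S,4'S)-3,3'-[(2R,3R)-2,3-dimethylbutanedioyl]bis(4-benzyl-1,3-oxazolidin-2-one) | O=C([C@H](C)[C@@H](C)C(=O)N1[C@@H](Cc2ccccc2)COC1=O)N1[C@@H](Cc2ccccc2)COC1=O | intermediate
4 | (2R,3R)-2,3-dimethylbutanedioic acid | OC(=O)[C@H](C)[C@@H](C)C(=O)O | intermediate
5 | (3R,4R)-3,4-dimethyloxolane-2,5-dione | C[C@H]1C(=O)OC(=O)[C@@H]1C | intermediate
6 | 4-bromo-2-methoxyphenol | COc1cc(Br)ccc1O | starting material
7 | 1-(benzyloxy)-4-bromo-2-methoxybenzene | COc1cc(Br)ccc1OCc1ccccc1 | intermediate
8 | [4-(benzyloxy)-3-methoxyphenyl]magnesium bromide | COc1cc([Mg]Br)ccc1OCc1ccccc1 | intermediate (titrated THF stock solution)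
9 | (2R,3R)-4-[4-(benzyloxy)-3-methoxyphenyl]-2,3-dimethyl-4-oxobutanoic acid | COc1cc(C(=O)[C@H](C)[C@@H](C)C(=O)O)ccc1OCc1ccccc1 | intermediate
10 | (2R,3R)-4-(4-hydroxy-3-methoxyphenyl)-2,3-dimethyl-4-oxobutanoic acid | COc1cc(C(=O)[C@H](C)[C@@H](C)C(=O)O)ccc1O | intermediate (not isolated)
11 | (2R,3S)-4-(4-hydroxy-3-methoxyphenyl)-2,3-dimethylbutanoic acid | COc1cc(C[C@H](C)[C@@H](C)C(=O)O)ccc1O | intermediate
12 | (2R,3S)-4-(4-hydroxy-3-methoxyphenyl)-N-methoxy-N,2,3-trimethylbutanamide | COc1cc(C[C@H](C)[C@@H](C)C(=O)N(C)OC)ccc1O | intermediate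
13 | (2R,3S)-4-(4-hydroxy-3-methoxyphenyl)-2,3-dimethylbutanal | COc1cc(C[C@H](C)[C@@H](C)C=O)ccc1O | intermediate
14 | (1S,2R,3S)-1-[4-(benzyloxy)-3-methoxyphenyl]-4-(4-hydroxy-3-methoxyphenyl)-2,3-dimethylbutan-1-ol | COc1cc(C[C@H](C)[C@@H](C)[C@H](O)c2ccc(OCc3ccccc3)c(OC)c2)ccc1O | intermediate (key-step precursor)
15 | 4-{(2S,3R,4S)-4-[4-(benzyloxy)-3-methoxyphenyl]-4-hydroxy-2,3-dimethylbutylidene}-2-methoxycyclohexa-2,5-dien-1-one | COC1=CC(=C[C@H](C)[C@@H](C)[C@H](O)c2ccc(OCc3ccccc3)c(OC)c2)C=CC1=O | intermediate (not isolated)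
16 | (2S,3R,4R,5R)-2-[4-(benzyloxy)-3-methoxyphenyl]-5-(4-hydroxy-3-methoxyphenyl)-3,4-dimethyloxolane | O1[C@@H](c2ccc(O)c(OC)c2)[C@H](C)[C@@H](C)[C@H]1c1ccc(OCc2ccccc2)c(OC)c1 | intermediate (key-step product)
17 | 4,4'-[(2S,3R,4R,5R)-3,4-dimethyloxolane-2,5-diyl]bis(2-methoxyphenol) | O1[C@@H](c2ccc(O)c(OC)c2)[C@H](C)[C@@H](C)[C@H]1c1ccc(O)c(OC)c1 | intermediate
18 | ethyl (R)-lactate | CCOC(=O)[C@@H](C)O | starting material
19 | diethyl (2S,2'S)-2,2'-{[(2S,3R,4R,5R)-3,4-dimethyloxolane-2,5-diyl]bis[(2-methoxy-4,1-phenylene)oxy]}dipropanoate | O1[C@@H](c2ccc(O[C@@H](C)C(=O)OCC)c(OC)c2)[C@H](C)[C@@H](C)[C@H]1c1ccc(O[C@@H](C)C(=O)OCC)c(OC)c1 | intermediate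
20 | (2S,2'S)-2,2'-{[(2S,3R,4R,5R)-3,4-dimethyloxolane-2,5-diyl]bis[(2-methoxy-4,1-phenylene)oxy]}bis(N-methoxy-N-methylpropanamide) | O1[C@@H](c2ccc(O[C@@H](C)C(=O)N(C)OC)c(OC)c2)[C@H](C)[C@@H](C)[C@H]1c1ccc(O[C@@H](C)C(=O)N(C)OC)c(OC)c1 | intermediate
21 | 4-bromo-1,2-dimethoxybenzene | COc1ccc(Br)cc1OC | starting material
22 | (3,4-dimethoxyphenyl)magnesium bromide | COc1ccc([Mg]Br)cc1OC | intermediate (not isolated)
23 | (2S,2'S)-2,2'-{[(2S,3R,4R,5R)-3,4-dimethyloxolane-2,5-diyl]bis[(2-methoxy-4,1-phenylene)oxy]}bis[1-(3,4-dimethoxyphenyl)propan-1-one] | O1[C@@H](c2ccc(O[C@@H](C)C(=O)c3ccc(OC)c(OC)c3)c(OC)c2)[C@H](C)[C@@H](C)[C@H]1c1ccc(O[C@@H](C)C(=O)c2ccc(OC)c(OC)c2)c(OC)c1 | intermediate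
24 | (1R,1'R,2S,2'S)-2,2'-{[(2S,3R,4R,5R)-3,4-dimethyloxolane-2,5-diyl]bis[(2-methoxy-4,1-phenylene)oxy]}bis[1-(3,4-dimethoxyphenyl)propan-1-ol] | COc1ccc([C@@H](O)[C@H](C)Oc2ccc([C@H]3O[C@@H](c4ccc(O[C@@H](C)[C@H](O)c5ccc(OC)c(OC)c5)c(OC)c4)[C@H](C)[C@H]3C)cc2OC)cc1OC | target

**Step count**
Total: 16 steps. Longest linear sequence: 14 steps (steps 1–3 and 6–16; steps 4 and 5 form a two-step side branch that feeds steps 6 and 10).

**Steps most likely to fail**

Step 11. The quinone methide may tautomerise to the styrene or add a second phenol intermolecularly, or the phenoxyl radical may couple ortho–ortho before the hydroxyl closes.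

Step 10. Facial selectivity in the addition to the α-methyl aldehyde may be poor, and the aldehyde may epimerise at its α-carbon. The fallback sets C1 by reagent control; it sets out from Weinreb amide 12 and comes back at 14. Arylmagnesium bromide 8 (3 equiv, THF, 0 °C) would convert 12 into (2R,3S)-1-[4-(benzyloxy)-3-methoxyphenyl]-4-(4-hydroxy-3-methoxyphenyl)-2,3-dimethylbutan-1-one F1. CBS reduction with (R)-1-methyl-3,3-diphenyl-tetrahydro-1H,3H-pyrrolo[1,2-c][1,3,2]oxazaborole (cat.) and BH3·SMe2 (excess, THF, −20 °C) should deliver hydride to the face that gives the 1S alcohol, against the substrate's own Felkin preference, and return to 14.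

Step 1. The one-electron oxidation may give low conversion, or the C–C coupling may show poor selection between the (R,R) and meso-type dimers. The fallback builds the same diacid by auxiliary-controlled alkylation; it sets out from 1 and 18 and comes back at 4. Tf2O/2,6-lutidine (CH2Cl2, −78 °C) would convert 18 into ethyl (R)-2-{[(trifluoromethyl)sulfonyl]oxy}propanoate F2. Lithium enolate 2 (from 1, LiN(iPr)2, THF, −78 °C) should displace the triflate with inversion, on the face away from the benzyl group, to give ethyl (2R,3R)-4-[(4S)-4-benzyl-2-oxo-1,3-oxazolidin-3-yl]-2,3-dimethyl-4-oxobutanoate F3. LiOH/H2O2, then LiOH (THF/H2O, 0 °C → rt), would remove the auxiliary and the ethyl ester to give 4.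

**Further compounds**
F1 | step 10 | (2R,3S)-1-[4-(benzyloxy)-3-methoxyphenyl]-4-(4-hydroxy-3-methoxyphenyl)-2,3-dimethylbutan-1-one | COc1cc(C[C@H](C)[C@@H](C)C(=O)c2ccc(OCc3ccccc3)c(OC)c2)ccc1O
F2 | step 1 | ethyl (R)-2-{[(trifluoromethyl)sulfonyl]oxy}propanoate | CCOC(=O)[C@@H](C)OS(=O)(=O)C(F)(F)F
F3 | step 1 | ethyl (2R,3R)-4-[(4S)-4-benzyl-2-oxo-1,3-oxazolidin-3-yl]-2,3-dimethyl-4-oxobutanoate | CCOC(=O)[C@H](C)[C@@H](C)C(=O)N1[C@@H](Cc2ccccc2)COC1=O
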